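**Plan**

1. Ring A is the 2,4,6-trihydroxyphenyl ketone ring, ring B the 2-hydroxyphenyl ring, and the chain runs from C1 (C=O) to C11. The first retrosynthetic cut is C1–C2, which gives a salicylaldehyde-type C–H donor (ring A, bought intact) and a terminal alkene.
2. The second cut opens ring B at C1'–C6' and C2'–C3'. Ring B has four neighbouring unsubstituted CH carbons (C3'–C6') beside the adjacent pair C1' (chain) and C2' (oxygen); this is the C3–C6 diene of 2H-pyran-2-one joined to the two carbons of an O-silyl ynol ether.
3. The third cut takes the ynol ether C≡C back to methyl undec-10-enoate and dibromomethane.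
4. Forward: ester → siloxyalkyne → ring B by pyrone Diels–Alder reaction with loss of CO2 → chain terminus joined to ring A by rhodium-catalysed hydroacylation → removal of two MOM acetals and one silyl ether.
5. Stereochemistry: the target has no stereocentre and no stereogenic double bond. The only stereocentres on the way are the bridgeheads of the racemic bicyclic adduct, and they vanish on aromatisation.

Key step: step 2

Assumption: the target is treated as the aromatic triphenol tautomer drawn in its SMILES, and compounds 1, 2, 3, 7 and 10 are taken as commercial.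

**Step 1**
Reactants: 1 methyl undec-10-enoate; 2 dibromomethane; 3 triisopropylsilyl trifluoromethanesulfonate
Product: 6 (dodec-11-en-1-yn-1-yloxy)triisopropylsilane, via lithium dibromoenolate 4 (not isolated), via lithium ynolate 5 (not isolated)
Conditions: 2, lithium 2,2,6,6-tetramethylpiperidide (LiTMP, 2.2 equiv), THF, −78 °C, then 1; n-BuLi, −78 → 0 °C; 3, −78 → 0 °C; filtration through Et3N-deactivated silica
Reagents that add atoms: none
Why: Kowalski ester homologation stopped at the ynolate: acylation of dibromomethyllithium by 1 and deprotonation give enolate 4, bromine–lithium exchange triggers the carbenoid 1,2-shift of the alkyl chain to ynolate 5 (the ester carbon ends up bearing oxygen, the carbon of 2 bearing the chain), and the bulky silyl triflate is known to trap such ynolates on oxygen, while the remote terminal alkene is inert to the lithium bases at or below 0 °C.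

**Step 2**
Reactants: 6 (dodec-11-en-1-yn-1-yloxy)triisopropylsilane; 7 2H-pyran-2-one
Product: 9 [2-(dec-9-en-1-yl)phenoxy]triisopropylsilane, via bicyclic lactone 8 (not isolated)
Conditions: 7 (3 equiv), PhMe (degassed), sealed tube, 140 °C, −CO2
Reagents that add atoms: none
Why: Proposed new method: the high-lying HOMO of the O-silyl ynol ether (largest coefficient on the chain-bearing carbon) should combine with the LUMO of the pyrone (largest coefficient on C6) in an inverse-electron-demand [4+2] cycloaddition across pyrone C3 and C6 to give bicyclic lactone 8, which at this temperature expels CO2 by retro-[4+2] and is thereby aromatised to 9. The closest known reactions are the thermal Diels–Alder/decarboxylation of 2-pyrones with alkynes (acetylenedicarboxylates, alkynylboronates, ynamines) and the thermal benzannulation of siloxyalkynes with vinylketenes, which shows that triisopropylsilyl ynol ethers tolerate prolonged heating; untested is the pairing of the parent, unactivated pyrone with a siloxyalkyne. Ring B closes as a six-membered carbocycle in an intermolecular [4+2] mode through two new C–C bonds (pyrone C3 to the oxygen-bearing alkyne carbon, pyrone C6 to the chain-bearing one), followed by extrusion of the lactone bridge. No stereocentre is set, because the two bridgehead centres of racemic 8 disappear on aromatisation. The step needs chemoselectivity for the alkyne over the terminal alkene, which the far more electron-rich ynol ether π-system secures, whereas regioselectivity is irrelevant because the pyrone carries only hydrogen on C3–C6 and both orientations collapse to the same ortho-disubstituted arene. The triisopropylsilyl group rules out the retro-ene fragmentation open to alkyl ynol ethers and retards the 1,3-shift of silicon from oxygen to carbon.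

**Step 3**
Reactants: 10 2,4,6-trihydroxybenzaldehyde
Product: 11 2-hydroxy-4,6-bis(methoxymethoxy)benzaldehyde
Conditions: MOMCl (2.1 equiv), i-Pr2NEt (2.5 equiv), CH2Cl2, 0 °C → rt
Reagents that add atoms: chloromethyl methyl ether, COCCl
Why: Base-mediated O-alkylation of phenols with an α-chloro ether (MOM acetal formation), selective because the para hydroxyl and one ortho hydroxyl react while the remaining ortho hydroxyl, hydrogen-bonded to the formyl oxygen, is the least nucleophilic and stays free as the chelating group for step 4, the usual outcome for 2,4,6-trihydroxyaryl carbonyl compounds with two equivalents of MOMCl.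

**Step 4**
Reactants: 9 [2-(dec-9-en-1-yl)phenoxy]triisopropylsilane; 11 2-hydroxy-4,6-bis(methoxymethoxy)benzaldehyde (1.5 equiv)
Product: 12 1-[2-hydroxy-4,6-bis(methoxymethoxy)phenyl]-11-{2-[(triisopropylsilyl)oxy]phenyl}undecan-1-one
Conditions: [Rh(cod)Cl]2 (2.5 mol %), MonoPhos (BINOL-derived phosphoramidite, 10 mol %), K3PO4 (10 mol %), 1,4-dioxane, 80 °C
Reagents that add atoms: none
Why: Chelation-assisted rhodium-catalysed intermolecular hydroacylation of an unactivated terminal alkene by a salicylaldehyde: the rhodium phenoxide of 11 inserts into the formyl C–H bond to give a five-membered acyl rhodium hydride chelate that resists decarbonylation, the alkene inserts into Rh–H with rhodium at the terminal carbon under control of the phosphoramidite, and C–C reductive elimination forges the C1–C2 bond of the linear ketone, the aryl silyl ether and the MOM acetals being inert to the weakly basic medium.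

**Step 5**
Reactants: 12 1-[2-hydroxy-4,6-bis(methoxymethoxy)phenyl]-11-{2-[(triisopropylsilyl)oxy]phenyl}undecan-1-one
Product: 13 1-(2,4,6-trihydroxyphenyl)-11-{2-[(triisopropylsilyl)oxy]phenyl}undecan-1-one
Conditions: HCl (3 M aq), MeOH/THF, 40 °C
Reagents that add atoms: none
Why: Acid-catalysed cleavage of the two methoxymethyl acetals by transacetalisation with methanol, under which the hindered aryl triisopropylsilyl ether, the saturated chain and the aryl ketone are expected to survive.

**Step 6**
Reactants: 13 1-(2,4,6-trihydroxyphenyl)-11-{2-[(triisopropylsilyl)oxy]phenyl}undecan-1-one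
Product: 14 1-(2,4,6-trihydroxyphenyl)-11-(2-hydroxyphenyl)undecan-1-one
Conditions: Bu4NF (TBAF), AcOH, THF, 0 °C → rt
Reagents that add atoms: none
Why: Fluoride-induced cleavage of the aryl silyl ether, driven by formation of the strong Si–F bond, with acetic acid buffering so that the electron-rich acylphloroglucinol is not exposed to strongly basic, oxidation-prone conditions.

**Compound list**

1 | methyl undec-10-enoate | C=CCCCCCCCCC(=O)OC | starting material
2 | dibromomethane | BrCBr | starting material
3 | triisopropylsilyl trifluoromethanesulfonate | CC(C)[Si](OS(=O)(=O)C(F)(F)F)(C(C)C)C(C)C | starting material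
4 | lithium 1,1-dibromododeca-1,11-dien-2-olate (not isolated) | [Li+].[O-]C(CCCCCCCCC=C)=C(Br)Br | intermediate
5 | lithium dodec-11-en-1-yn-1-olate (not isolated) | [Li+].[O-]C#CCCCCCCCCC=C | intermediate
6 | (dodec-11-en-1-yn-1-yloxy)triisopropylsilane | C=CCCCCCCCCC#CO[Si](C(C)C)(C(C)C)C(C)C | intermediate
7 | 2H-pyran-2-one | O=C1C=CC=CO1 | starting material
8 | rac-(1R,4S)-6-(dec-9-en-1-yl)-5-[(triisopropylsilyl)oxy]-2-oxabicyclo[2.2.2]octa-5,7-dien-3-one (racemic, one enantiomer drawn; not isolated) | C=CCCCCCCCCC1=C(O[Si](C(C)C)(C(C)C)C(C)C)[C@@H]2C=C[C@H]1OC2=O | intermediate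
9 | [2-(dec-9-en-1-yl)phenoxy]triisopropylsilane | C=CCCCCCCCCc1ccccc1O[Si](C(C)C)(C(C)C)C(C)C | intermediate
10 | 2,4,6-trihydroxybenzaldehyde | O=Cc1c(O)cc(O)cc1O | starting material
11 | 2-hydroxy-4,6-bis(methoxymethoxy)benzaldehyde | O=Cc1c(O)cc(OCOC)cc1OCOC | intermediate
12 | 1-[2-hydroxy-4,6-bis(methoxymethoxy)phenyl]-11-{2-[(triisopropylsilyl)oxy]phenyl}undecan-1-one | O=C(CCCCCCCCCCc1ccccc1O[Si](C(C)C)(C(C)C)C(C)C)c1c(O)cc(OCOC)cc1OCOC | intermediate
13 | 1-(2,4,6-trihydroxyphenyl)-11-{2-[(triisopropylsilyl)oxy]phenyl}undecan-1-one | O=C(CCCCCCCCCCc1ccccc1O[Si](C(C)C)(C(C)C)C(C)C)c1c(O)cc(O)cc1O | intermediate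
14 | 1-(2,4,6-trihydroxyphenyl)-11-(2-hydroxyphenyl)undecan-1-one | O=C(CCCCCCCCCCc1ccccc1O)c1c(O)cc(O)cc1O | target

**Count**

Total step count: 6.
Longest linear sequence: 5 steps (steps 1, 2, 4, 5, 6, from ester 1 to target 14); step 3 is a one-step side branch.

**Steps most likely to fail**

Step 2. The cycloaddition to the only weakly electron-poor parent pyrone may be slower than thermal migration of silicon from oxygen to carbon (ynol ether to silylketene) or than self-condensation of the pyrone, so that the alkyne is consumed unproductively. A Lewis acid such as AgNTf2 to lower the temperature would change the conditions only. The fallback buys ring B and uses known chemistry. It sets out from silyl triflate 3: commercial 2-bromophenol is silylated with 3 (2,6-lutidine, CH2Cl2, 0 °C) to (2-bromophenoxy)triisopropylsilane F1. Zinc insertion into commercial 10-bromodec-1-ene (Zn dust, LiCl, THF, 40 °C) gives dec-9-en-1-ylzinc bromide F2. Negishi coupling of the two (Pd(OAc)2, SPhos, THF, rt to 50 °C) should deliver arene 9, where the route is rejoined before step 4.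

Step 4. The rhodium hydride may move the terminal double bond into the chain faster than the C–C bond forms, branched insertion may compete, and decarbonylation of the electron-rich aldehyde may deactivate the catalyst as a rhodium carbonyl. The fallback sets out from alkene 9. Cross-metathesis with acrylonitrile (second-generation Hoveyda–Grubbs catalyst, CH2Cl2, 40 °C) should give, mainly as the Z isomer, (Z)-11-{2-[(triisopropylsilyl)oxy]phenyl}undec-2-enenitrile F3; the minor E isomer converges in the next operation. Hydrogenation of the C=C bond (H2, Pd/C, EtOAc, rt) gives 11-{2-[(triisopropylsilyl)oxy]phenyl}undecanenitrile F4. Houben–Hoesch acylation of commercial phloroglucinol with F4 (ZnCl2, HCl gas, Et2O, 0 °C) gives 1-(2,4,6-trihydroxyphenyl)-11-{2-[(triisopropylsilyl)oxy]phenyl}undecan-1-iminium chloride F5, whose hydrolysis in warm water gives ketone 13. The route is rejoined at 13 before step 6, and steps 3 and 5 are then not needed.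

Step 1. The carbenoid rearrangement may stay incomplete, residual n-BuLi may transfer butyl to the silyl triflate, and the acid-labile siloxyalkyne may hydrolyse on work-up or chromatography. The fallback makes the ynolate by acetylide oxidation and sets out from ester 1. Reduction with i-Bu2AlH (CH2Cl2, −78 °C) gives undec-10-enal F6. Ohira–Bestmann homologation (dimethyl (1-diazo-2-oxopropyl)phosphonate, K2CO3, MeOH, rt) gives dodec-1-en-11-yne F7. Deprotonation with n-BuLi (THF, −78 °C) gives lithium dodec-11-en-1-yn-1-ide F8, which t-BuOOLi (−78 → 0 °C) oxidises to ynolate 5. The route is rejoined at 5, which is silylated with 3 as in step 1 to give 6.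

**Further compounds**

F1 | step 2 | (2-bromophenoxy)triisopropylsilane | CC(C)[Si](Oc1ccccc1Br)(C(C)C)C(C)C
F2 | step 2 | dec-9-en-1-ylzinc bromide | C=CCCCCCCCC[Zn]Br
F3 | step 4 | (Z)-11-{2-[(triisopropylsilyl)oxy]phenyl}undec-2-enenitrile | N#C/C=C\CCCCCCCCc1ccccc1O[Si](C(C)C)(C(C)C)C(C)C
F4 | step 4 | 11-{2-[(triisopropylsilyl)oxy]phenyl}undecanenitrile | N#CCCCCCCCCCCc1ccccc1O[Si](C(C)C)(C(C)C)C(C)C
F5 | step 4 | 1-(2,4,6-trihydroxyphenyl)-11-{2-[(triisopropylsilyl)oxy]phenyl}undecan-1-iminium chloride | [NH2+]=C(CCCCCCCCCCc1ccccc1O[Si](C(C)C)(C(C)C)C(C)C)c1c(O)cc(O)cc1O.[Cl-]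
F6 | step 1 | undec-10-enal | C=CCCCCCCCCC=O
F7 | step 1 | dodec-1-en-11-yne | C=CCCCCCCCCC#C
F8 | step 1 | lithium dodec-11-en-1-yn-1-ide | [Li]C#CCCCCCCCCC=C
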